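**Plan**

- Numbering of the target: quinone ring C1 (C=O), C2 (side chain), C3 (OMe), C4 (C=O), C5 (OMe), C6 (H). Retrosynthetically, the C4 carbonyl goes back to an aryl methyl ether (quinone to para-methoxyphenol), and the side-chain ketone and the C1 oxygen are tied together as the cyclic enol ether of a 2-aryl-4H-chromene, the double-bond isomer of a 2-aryl-2H-chromene.
- The 2H-chromene is cut at the ring C2–chain carbon bond, the ring C1–O bond and the O–CH(aryl) bond of the pyran, giving 3,4,5-trimethoxybenzyne and (E)-3,4-dimethoxycinnamaldehyde.
- Enabling feature: ring carbon C2 carries the chain, its neighbour C1 carries oxygen and its other neighbour C3 carries a methoxy group. A carbon/oxygen ortho pair with a methoxy flanking the carbon end is what a 3-methoxyaryne gives when a carbonyl adds oxygen-first; C1, C2, that oxygen and the three chain carbons then form the pyran ring.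
- Forward: 3,4,5-trimethoxyphenol is converted to the ortho-silylaryl triflate (three steps); the aryne annulation closes the only ring made in the route (the pyran); a base-catalysed double-bond shift and acid hydrolysis open it to the phenolic dihydrochalcone; PhI(OAc)2 gives the quinone.
- Stereochemistry: the target is achiral. The single stereocentre formed in the key step (chromene C2) is racemic and is removed in the next step.

Key step: step 4

Remark: 3,4,5-trimethoxyphenol and (E)-3,4-dimethoxycinnamaldehyde are assumed to be purchased.

**Route**

Step 1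
Reactants: 1 3,4,5-trimethoxyphenol
Product: 2 2-bromo-3,4,5-trimethoxyphenol
Conditions: NBS (1.0 equiv), CH2Cl2, −78 → 0 °C, dark
Reagents that add atoms: N-bromosuccinimide, O=C1CCC(=O)N1Br
Why: Electrophilic aromatic bromination; the two free ring positions of 1 are equivalent and each is activated by the ortho hydroxyl, an ortho methoxy and a para methoxy group, so one equivalent of NBS at low temperature should give the only possible monobromide.

Step 2
Reactants: 2 2-bromo-3,4,5-trimethoxyphenol
Product: 3 (2-bromo-3,4,5-trimethoxyphenoxy)trimethylsilane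
Conditions: HMDS (1.5 equiv), THF, reflux; volatiles evaporated, crude product used directly
Reagents that add atoms: hexamethyldisilazane, C[Si](C)(C)N[Si](C)(C)C
Why: O-Silylation of a phenol with HMDS, driven by loss of ammonia, is the standard first stage of silylaryl triflate synthesis and needs no base that could disturb the aryl bromide.

Step 3
Reactants: 3 (2-bromo-3,4,5-trimethoxyphenoxy)trimethylsilane
Product: 6 3,4,5-trimethoxy-2-(trimethylsilyl)phenyl trifluoromethanesulfonate, via aryllithium 4 (not isolated), via lithium silylphenoxide 5 (not isolated)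
Conditions: n-BuLi (1.1 equiv), THF, −100 → −78 °C; then Tf2O (1.2 equiv), −100 → −78 °C; cold aq NaHCO3
Reagents that add atoms: trifluoromethanesulfonic anhydride, O=S(=O)(OS(=O)(=O)C(F)(F)F)C(F)(F)F
Why: Bromine–lithium exchange gives the aryllithium, which should undergo the anionic 1,3 O-to-C silyl shift (retro-Brook rearrangement) driven by phenoxide formation, and the phenoxide is then trapped by O-sulfonylation with Tf2O.

Step 4
Reactants: 6 3,4,5-trimethoxy-2-(trimethylsilyl)phenyl trifluoromethanesulfonate; 7 (E)-3,4-dimethoxycinnamaldehyde
Product: 11 2-(3,4-dimethoxyphenyl)-5,6,7-trimethoxy-2H-chromene (racemic), via 3,4,5-trimethoxybenzyne 8 (not isolated), via benzoxete 9 (not isolated), via ortho-quinone methide 10 (not isolated)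
Conditions: 7 (2.0 equiv), CsF (3.0 equiv), MeCN, 25 °C, 6 added over 4 h by syringe pump; then 40 °C, 2 h; chromatography on Et3N-deactivated silica
Reagents that add atoms: none
Why: Fluoride attacks silicon in 6 and triflate leaves from the neighbouring carbon, so that 3,4,5-trimethoxybenzyne 8 is released slowly into an excess of enal 7. The carbonyl oxygen of 7 adds to the aryne carbon that lies away from the flanking methoxy group and the aryl anion so formed closes onto the carbonyl carbon (stepwise [2+2] addition, the four-membered oxete ring of 9 being closed by C–C bond formation); 4π ring opening of 9 then gives ortho-quinone methide 10. Thermal disrotatory oxa-6π electrocyclisation of the 1-oxatriene in 10 closes the six-membered pyran ring by O–C bond formation at the carbon bearing the dimethoxyphenyl group and restores the benzene ring. The closest known reaction type is the insertion of arynes into the C=O bond of aldehydes, which with α,β-unsaturated aldehydes is a known aryne route to 2H-chromenes. The one new stereocentre (chromene C2) has no controlling element, should form racemic and is removed in step 5. The selectivity needed is regiochemical (oxygen on the aryne carbon next to C–H, carbon on the one next to C–OMe) and is secured by the methoxy group beside the triple bond, which distorts the aryne so that the remote carbon is the more electrophilic and inductively stabilises the negative charge developing at the adjacent carbon; slow aryne release keeps a second aryne from intercepting 10.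

Step 5
Reactants: 11 2-(3,4-dimethoxyphenyl)-5,6,7-trimethoxy-2H-chromene (racemic)
Product: 13 1-(3,4-dimethoxyphenyl)-3-(2-hydroxy-4,5,6-trimethoxyphenyl)propan-1-one, via 4H-chromene enol ether 12 (not isolated)
Conditions: t-BuOK (0.3 equiv), DMSO, 25 °C, argon; then 1 M aq HCl–THF (1:3), 25 °C
Reagents that add atoms: water, O
Why: Base-catalysed prototropic isomerisation of the allylic benzylic ether to the enol ether (C2–H is doubly activated and the new C2=C3 bond is conjugated to both the ring oxygen and the dimethoxyphenyl ring) should be followed by acid hydrolysis of the cyclic enol ether, in which C3 is protonated and water adds at C2 to release the phenol and the aryl ketone.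

Step 6
Reactants: 13 1-(3,4-dimethoxyphenyl)-3-(2-hydroxy-4,5,6-trimethoxyphenyl)propan-1-one
Product: 14 evelynin, 2-[3-(3,4-dimethoxyphenyl)-3-oxopropyl]-3,5-dimethoxycyclohexa-2,5-diene-1,4-dione
Conditions: PhI(OAc)2 (1.2 equiv), MeCN–H2O (2:1), 0 °C
Reagents that add atoms: water, O
Why: Oxidative demethylation of a para-methoxyphenol by the trivalent iodine reagent: ligand exchange at iodine, attack of water at the para carbon, loss of iodobenzene and collapse of the hemiketal with loss of methanol should give the para-quinone, while the acyl-deactivated dimethoxyphenyl ketone ring is left untouched.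

**Compound list**

1 | 3,4,5-trimethoxyphenol | COc1cc(O)cc(OC)c1OC | starting material
2 | 2-bromo-3,4,5-trimethoxyphenol | COc1cc(O)c(Br)c(OC)c1OC | intermediate
3 | (2-bromo-3,4,5-trimethoxyphenoxy)trimethylsilane | COc1cc(O[Si](C)(C)C)c(Br)c(OC)c1OC | intermediate
4 | [2,3,4-trimethoxy-6-(trimethylsilyloxy)phenyl]lithium | COc1cc(O[Si](C)(C)C)c([Li])c(OC)c1OC | intermediate
5 | lithium 3,4,5-trimethoxy-2-(trimethylsilyl)phenoxide | [Li+].[O-]c1cc(OC)c(OC)c(OC)c1[Si](C)(C)C | intermediate
6 | 3,4,5-trimethoxy-2-(trimethylsilyl)phenyl trifluoromethanesulfonate | COc1cc(OS(=O)(=O)C(F)(F)F)c([Si](C)(C)C)c(OC)c1OC | intermediate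
7 | (E)-3,4-dimethoxycinnamaldehyde | COc1ccc(/C=C/C=O)cc1OC | starting material
8 | 3,4,5-trimethoxybenzyne (1,2-didehydro-3,4,5-trimethoxybenzene) | COC1=CC#CC(OC)=C1OC | intermediate
9 | 2-[(E)-2-(3,4-dimethoxyphenyl)ethenyl]-3,4,5-trimethoxy-2H-benzo[b]oxete (racemic) | COc1cc2OC(/C=C/c3ccc(OC)c(OC)c3)c2c(OC)c1OC | intermediate
10 | (6Z)-6-[(2E)-3-(3,4-dimethoxyphenyl)prop-2-en-1-ylidene]-3,4,5-trimethoxycyclohexa-2,4-dien-1-one | O=C1C=C(OC)C(OC)=C(OC)/C1=C/C=C/c1ccc(OC)c(OC)c1 | intermediate
11 | 2-(3,4-dimethoxyphenyl)-5,6,7-trimethoxy-2H-chromene (racemic) | COc1cc2OC(c3ccc(OC)c(OC)c3)C=Cc2c(OC)c1OC | intermediate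
12 | 2-(3,4-dimethoxyphenyl)-5,6,7-trimethoxy-4H-chromene | COc1cc2OC(c3ccc(OC)c(OC)c3)=CCc2c(OC)c1OC | intermediate
13 | 1-(3,4-dimethoxyphenyl)-3-(2-hydroxy-4,5,6-trimethoxyphenyl)propan-1-one | COc1cc(O)c(CCC(=O)c2ccc(OC)c(OC)c2)c(OC)c1OC | intermediate
14 | evelynin, 2-[3-(3,4-dimethoxyphenyl)-3-oxopropyl]-3,5-dimethoxycyclohexa-2,5-diene-1,4-dione | COC1=CC(=O)C(CCC(=O)c2ccc(OC)c(OC)c2)=C(OC)C1=O | target

**Step count**

Total steps: 6. Longest linear sequence: 6 steps (from 1 to 14).

**Steps most likely to fail and fallbacks**

Step 4 (aryne annulation). Carbonyl addition to the hindered, electron-rich aryne may be slower than aryne self-consumption, the quinone methide may be captured by a second aryne, or the orientation of addition may erode; the chromene would then form inefficiently or as a regioisomer mixture. The fallback sets out from phenol 1 and aldehyde 7 and generates the same ortho-quinone methide from the phenol side. Heating 1 and 7 with PhB(OH)2 and catalytic propionic acid in toluene with azeotropic removal of water should give, by boron-templated ortho-hydroxyalkylation, 4-[(E)-2-(3,4-dimethoxyphenyl)ethenyl]-5,6,7-trimethoxy-2-phenyl-4H-1,3,2-benzodioxaborinine F1. On continued heating F1 should extrude the boron unit to give ortho-quinone methide 10, which closes to chromene 11, where the route is rejoined. The two free ortho positions of 1 are equivalent, so only the 5,6,7-trimethoxy isomer can arise.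

Step 5 (double-bond shift and hydrolysis). The proton shift may stay incomplete, the delocalised anion may be oxidised or decompose, and unisomerised chromene may disproportionate under the acid. The fallback sets out from 11 and replaces the isomerisation by an oxidation–reduction pair. Hydride abstraction at C2 with Ph3CBF4 in CH2Cl2 should give 2-(3,4-dimethoxyphenyl)-5,6,7-trimethoxychromenylium tetrafluoroborate F2. Stirring F2 in aqueous NaHCO3–MeOH should hydrate C2 and open the hemiketal to (E)-1-(3,4-dimethoxyphenyl)-3-(2-hydroxy-4,5,6-trimethoxyphenyl)prop-2-en-1-one F3. Hydrogenation of the enone double bond (H2, 1 atm, 10% Pd/C, EtOAc, stopped after one equivalent) should then give 13, where the route is rejoined.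

Step 3 (silyl migration and triflation). The O-to-C silyl migration may be slow in the doubly flanked, methoxy-chelated aryllithium, so that proton quench or attack of the base at silicon competes, and the silyl group may be lost from the very electron-rich ring during triflation. The fallback sets out from 1 and installs silicon by directed ortho-metalation instead of halogen–metal exchange, bypassing steps 1 and 2. Carbamoylation (ClC(O)NEt2, NaH, THF) should give 3,4,5-trimethoxyphenyl N,N-diethylcarbamate F4. Lithiation between the carbamate and the neighbouring methoxy group (s-BuLi, TMEDA, THF, −78 °C) and quench with Me3SiCl should give 3,4,5-trimethoxy-2-(trimethylsilyl)phenyl N,N-diethylcarbamate F5. Reductive removal of the carbamoyl group (LiAlH4, THF, 0 → 25 °C) should give 3,4,5-trimethoxy-2-(trimethylsilyl)phenol F6, and Tf2O with pyridine in CH2Cl2 at 0 °C should give 6, where the route is rejoined.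

**Further compounds**

F1 | step 4 | 4-[(E)-2-(3,4-dimethoxyphenyl)ethenyl]-5,6,7-trimethoxy-2-phenyl-4H-1,3,2-benzodioxaborinine (racemic) | COc1cc2OB(c3ccccc3)OC(/C=C/c3ccc(OC)c(OC)c3)c2c(OC)c1OC
F2 | step 5 | 2-(3,4-dimethoxyphenyl)-5,6,7-trimethoxychromenylium tetrafluoroborate | COc1cc2[o+]c(-c3ccc(OC)c(OC)c3)ccc2c(OC)c1OC.F[B-](F)(F)F
F3 | step 5 | (E)-1-(3,4-dimethoxyphenyl)-3-(2-hydroxy-4,5,6-trimethoxyphenyl)prop-2-en-1-one | COc1cc(O)c(/C=C/C(=O)c2ccc(OC)c(OC)c2)c(OC)c1OC
F4 | step 3 | 3,4,5-trimethoxyphenyl N,N-diethylcarbamate | CCN(CC)C(=O)Oc1cc(OC)c(OC)c(OC)c1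
F5 | step 3 | 3,4,5-trimethoxy-2-(trimethylsilyl)phenyl N,N-diethylcarbamate | CCN(CC)C(=O)Oc1cc(OC)c(OC)c(OC)c1[Si](C)(C)C
F6 | step 3 | 3,4,5-trimethoxy-2-(trimethylsilyl)phenol | COc1cc(O)c([Si](C)(C)C)c(OC)c1OC
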